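**Retrosynthetic overview**
- The route rests on ring B (the phenol ring): its C6–Br carbon lies between the phenol carbon C1 and the unsubstituted C5–H. C6 is therefore read as a CBr unit inserted into the C1–C5 bond of a five-membered ring that already holds C1–O, C2–OAr and C3–OMe.
- The target is cut back to the ring B monobromophenol (last bromine at C4, para to OH, by NBS). That phenol is cut to a tert-butyldimethylsilyl dienol ether of a cyclopentenone plus bromoform (dibromocarbene one-carbon ring expansion with aromatization, the only ring formed).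
- The dienol ether comes from the 3-methoxy-2-aryloxycyclopentenone, this from the enolized 2-aryloxycyclopentane-1,3-dione, and this from 2-diazocyclopentane-1,3-dione plus the ring A phenol (Rh2(OAc)4 O–H insertion makes the C2–OAr bond).
- Ring A is bought: 3,5-dibromo-2-hydroxybenzaldehyde is O-methylated and converted to the phenol by Baeyer–Villiger oxidation.

Key step: step 7

Remark on the chemistry: the target has no stereocentre, and the bicyclic dibromocyclopropane of the key step is a racemic, cis-fused intermediate that is not isolated, so no stereocontrol is needed. The 2-aryloxy-1,3-dione is written as its enol.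

**Step 1**
Reactants: 1 3,5-dibromo-2-hydroxybenzaldehyde
Product: 2 3,5-dibromo-2-methoxybenzaldehyde
Conditions: MeI, K2CO3, DMF, rt
Reagents that add atoms: iodomethane, CI
Why: Williamson O-methylation of the acidic ortho-bromophenol, to which the aldehyde and the aryl bromides are inert.

**Step 2**
Reactants: 2 3,5-dibromo-2-methoxybenzaldehyde
Product: 4 3,5-dibromo-2-methoxyphenol, via aryl formate 3 (not isolated)
Conditions: mCPBA, CH2Cl2, 40 °C; aq NaHCO3 wash; then K2CO3 (cat.), MeOH, rt
Reagents that add atoms: meta-chloroperbenzoic acid, OOC(=O)c1cccc(Cl)c1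
Why: Baeyer–Villiger oxidation in which the aryl group, activated by its ortho methoxy donor, migrates to oxygen in the peracid adduct, followed by base-catalysed methanolysis of the aryl formate.

**Step 3**
Reactants: 5 cyclopentane-1,3-dione
Product: 6 2-diazocyclopentane-1,3-dione
Conditions: 4-acetamidobenzenesulfonyl azide, Et3N, MeCN, 0 °C to rt
Reagents that add atoms: 4-acetamidobenzenesulfonyl azide, CC(=O)Nc1ccc(cc1)S(=O)(=O)N=[N+]=[N-]
Why: Regitz diazo transfer to the doubly activated C2 methylene of the 1,3-dione under amine base.

**Step 4**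
Reactants: 6 2-diazocyclopentane-1,3-dione; 4 3,5-dibromo-2-methoxyphenol
Product: 7 2-(3,5-dibromo-2-methoxyphenoxy)-3-hydroxycyclopent-2-en-1-one
Conditions: Rh2(OAc)4 (2 mol %), 4 (1.5 equiv), ClCH2CH2Cl, 70 °C, slow addition of 6; product taken into aq NaHCO3 and re-acidified
Reagents that add atoms: none
Why: Carbenoid O–H insertion, in which dirhodium tetraacetate turns the diazo dione into an electrophilic acceptor/acceptor carbenoid that is captured by the phenol oxygen and then shifts a proton, so the C2–OAr bond forms without touching the aryl bromides and the product rests as the enol.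

**Step 5**
Reactants: 7 2-(3,5-dibromo-2-methoxyphenoxy)-3-hydroxycyclopent-2-en-1-one
Product: 8 2-(3,5-dibromo-2-methoxyphenoxy)-3-methoxycyclopent-2-en-1-one
Conditions: Me3SiCHN2, MeOH/PhMe, 0 °C to rt
Reagents that add atoms: trimethylsilyldiazomethane, C[Si](C)(C)C=[N+]=[N-]
Why: Diazoalkane O-methylation of the vinylogous acid, which can give only one vinylogous ester because the two enol oxygens are equivalent by symmetry.

**Step 6**
Reactants: 8 2-(3,5-dibromo-2-methoxyphenoxy)-3-methoxycyclopent-2-en-1-one
Product: 10 tert-butyl{[5-(3,5-dibromo-2-methoxyphenoxy)-4-methoxycyclopenta-1,4-dien-1-yl]oxy}dimethylsilane, via lithium dienolate 9 (not isolated)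
Conditions: LiN(SiMe3)2 (1.05 equiv), THF, −78 °C; TBSCl, DMPU, −78 to −20 °C; cold pentane/aq NaHCO3 work-up, used crude at once
Reagents that add atoms: tert-butyldimethylsilyl chloride, CC(C)(C)[Si](C)(C)Cl
Why: Kinetic deprotonation of the vinylogous ester at the α' CH2 gives the cross-conjugated dienolate, which is O-silylated (silyl enol ether formation); LiN(SiMe3)2 is used in place of LDA so that the ring A C–H flanked by two bromines is not metalated.

**Step 7**
Reactants: 10 tert-butyl{[5-(3,5-dibromo-2-methoxyphenoxy)-4-methoxycyclopenta-1,4-dien-1-yl]oxy}dimethylsilane; 11 bromoform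
Product: 14 6-bromo-2-(3,5-dibromo-2-methoxyphenoxy)-3-methoxyphenol, via dibromocyclopropane 12 (not isolated), via aryl silyl ether 13 (not isolated)
Conditions: CHBr3 (1.5 equiv), KOtBu (2.5 equiv, added last in portions), pentane/PhMe, −40 to 0 °C; filter, concentrate; then Bu4NF, THF, 0 °C; 1 M HCl work-up
Reagents that add atoms: bromoform (compound 11), BrC(Br)Br
Why: Proposed new method: KOtBu converts bromoform into dibromocarbene by α-elimination, and this electrophile should add to the C1=C5(H) silyl enol ether bond of 10, since attack at the unsubstituted terminus C5 places the developing positive charge on C1, where the siloxy oxygen and, through the diene, the C3 methoxy group stabilise it, while the other double bond is tetrasubstituted and screened by the aryloxy group. The 6,6-dibromobicyclo[3.1.0]hexene 12 should then lose its endo bromide with disrotatory cyclopropyl-to-allyl opening of the ring-fusion bond, so ring B is closed by one-carbon ring expansion of the five-membered ring (two new C–C bonds to the CBr carbon) and not by cyclisation of an open chain. The ring-opened cation is an arenium ion that loses a proton from the former CH2 carbon to the second equivalent of KOtBu, which gives aryl silyl ether 13 with the bromine ortho to the oxygen, and Bu4NF then frees phenol 14. The closest known reactions are the dihalocarbene ring expansion of cyclic silyl enol ethers to 2-halo enones and the dihalocarbene conversion of cyclopentadienes and indenes into halobenzenes and 2-halonaphthalenes; joining the two on a trioxygenated siloxycyclopentadiene is the untested part. No stereocentre is created in the product, because the two of racemic 12 vanish on aromatisation. The step needs site selectivity between the two double bonds and an unscrambled diene: the first is secured by the electronic and steric bias named above, the second by reaction below 0 °C and by adding KOtBu last so that it is consumed by the far more acidic bromoform and not by the ring CH2, and the silyl group keeps the phenol masked from Reimer–Tiemann attack by surplus carbene.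

**Step 8**
Reactants: 14 6-bromo-2-(3,5-dibromo-2-methoxyphenoxy)-3-methoxyphenol
Product: 15 4,6-dibromo-2-(3,5-dibromo-2-methoxyphenoxy)-3-methoxyphenol
Conditions: NBS (1.0 equiv), MeCN, 0 °C
Reagents that add atoms: N-bromosuccinimide, O=C1CCC(=O)N1Br
Why: Electrophilic aromatic bromination should occur only at C4 of ring B, the one open position that is para to the free hydroxyl and ortho to the methoxy group, whereas C5 is activated only by the aryloxy group and ring A is deactivated by two bromines.

**Compound list**
1 | 3,5-dibromo-2-hydroxybenzaldehyde | O=Cc1cc(Br)cc(Br)c1O | starting material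
2 | 3,5-dibromo-2-methoxybenzaldehyde | COc1c(Br)cc(Br)cc1C=O | intermediate
3 | 3,5-dibromo-2-methoxyphenyl formate | COc1c(Br)cc(Br)cc1OC=O | intermediate (not isolated)
4 | 3,5-dibromo-2-methoxyphenol | COc1c(Br)cc(Br)cc1O | intermediate
5 | cyclopentane-1,3-dione | O=C1CCC(=O)C1 | starting material
6 | 2-diazocyclopentane-1,3-dione | [N-]=[N+]=C1C(=O)CCC1=O | intermediate
7 | 2-(3,5-dibromo-2-methoxyphenoxy)-3-hydroxycyclopent-2-en-1-one | O=C1CCC(O)=C1Oc1cc(Br)cc(Br)c1OC | intermediate
8 | 2-(3,5-dibromo-2-methoxyphenoxy)-3-methoxycyclopent-2-en-1-one | COC1=C(Oc2cc(Br)cc(Br)c2OC)C(=O)CC1 | intermediate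
9 | lithium 5-(3,5-dibromo-2-methoxyphenoxy)-4-methoxycyclopenta-1,4-dien-1-olate | [Li+].[O-]C1=CCC(OC)=C1Oc1cc(Br)cc(Br)c1OC | intermediate (not isolated)
10 | tert-butyl{[5-(3,5-dibromo-2-methoxyphenoxy)-4-methoxycyclopenta-1,4-dien-1-yl]oxy}dimethylsilane | CC(C)(C)[Si](C)(C)OC1=CCC(OC)=C1Oc1cc(Br)cc(Br)c1OC | intermediate
11 | bromoform | BrC(Br)Br | starting material
12 | tert-butyl{[6,6-dibromo-2-(3,5-dibromo-2-methoxyphenoxy)-3-methoxybicyclo[3.1.0]hex-2-en-1-yl]oxy}dimethylsilane (racemic, cis-fused) | CC(C)(C)[Si](C)(C)OC12C(Oc3cc(Br)cc(Br)c3OC)=C(OC)CC1C2(Br)Br | intermediate (not isolated)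
13 | tert-butyl[6-bromo-2-(3,5-dibromo-2-methoxyphenoxy)-3-methoxyphenoxy]dimethylsilane | COc1ccc(Br)c(O[Si](C)(C)C(C)(C)C)c1Oc1cc(Br)cc(Br)c1OC | intermediate (not isolated)
14 | 6-bromo-2-(3,5-dibromo-2-methoxyphenoxy)-3-methoxyphenol | COc1ccc(Br)c(O)c1Oc1cc(Br)cc(Br)c1OC | intermediate
15 | 4,6-dibromo-2-(3,5-dibromo-2-methoxyphenoxy)-3-methoxyphenol | COc1c(Br)cc(Br)cc1Oc1c(O)c(Br)cc(Br)c1OC | target

**Step count**
Total step count: 8. Longest linear sequence: 7 steps (steps 1, 2, 4, 5, 6, 7, 8, from compound 1).

**Steps most likely to fail**

Step 7. The carbene may add without site selectivity, or the diene may be scrambled by deprotonation or 1,5-hydrogen shift before the carbene arrives, or the carbene may be consumed by alkoxide. The fallback uses known chemistry, sets out from compound 4 and comes back at compound 15. Phenol 4 displaces fluoride from 2-fluoro-3-methoxybenzaldehyde (COc1cccc(C=O)c1F) by nucleophilic aromatic substitution (K2CO3, DMAc, 120 °C) to give 2-(3,5-dibromo-2-methoxyphenoxy)-3-methoxybenzaldehyde F1. Baeyer–Villiger oxidation with mCPBA in CH2Cl2 gives 2-(3,5-dibromo-2-methoxyphenoxy)-3-methoxyphenyl formate F2, and methanolysis (K2CO3 cat., MeOH) gives 2-(3,5-dibromo-2-methoxyphenoxy)-3-methoxyphenol F3. Two equivalents of NBS in MeCN at 0 °C should then brominate ring B ortho and para to the hydroxyl, the two positions that are also para and ortho to the methoxy group, which gives compound 15.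

Step 6. The amide base may metalate ring A between the bromines, or the diene may undergo 1,5-hydrogen shift and Diels–Alder dimerisation during work-up. The fallback sets out from compound 8 and comes back at compound 15. Soft enolisation with TBSOTf and Et3N in CH2Cl2 (−78 to 0 °C) uses no metal amide and is expected to give 10 together with, or replaced by, its positional isomer tert-butyl{[2-(3,5-dibromo-2-methoxyphenoxy)-3-methoxycyclopenta-1,3-dien-1-yl]oxy}dimethylsilane F4, whose ring CH2 lies next to the C–OSi carbon. The crude diene is taken through the conditions of step 7. In F4 the carbene should add to the methyl enol ether C=C(H) bond and give tert-butyl{[6,6-dibromo-2-(3,5-dibromo-2-methoxyphenoxy)-1-methoxybicyclo[3.1.0]hex-2-en-3-yl]oxy}dimethylsilane F5. Ring opening and proton loss give tert-butyl[4-bromo-2-(3,5-dibromo-2-methoxyphenoxy)-3-methoxyphenoxy]dimethylsilane F6, and Bu4NF gives 4-bromo-2-(3,5-dibromo-2-methoxyphenoxy)-3-methoxyphenol F7, in which the carbene-derived bromine is para to the hydroxyl. NBS then brominates the open position ortho to the hydroxyl and para to the methoxy group, so F7 and any 14 formed from 10 in the same mixture both end at compound 15.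

Step 4. Capture of the carbenoid by the hindered, electron-poor phenol may be slow, so that Wolff rearrangement, carbenoid dimerisation or insertion into the enol O–H of the product takes over. The fallback sets out from compound 4 and comes back at compound 7. Phenol 4 is O-alkylated with methyl 5-bromo-4-oxopentanoate (COC(=O)CCC(=O)CBr; K2CO3, acetone, rt) to give methyl 5-(3,5-dibromo-2-methoxyphenoxy)-4-oxopentanoate F8. KOtBu in THF then closes the five-membered ring by intramolecular Claisen (Dieckmann-type) acylation of the aryloxymethyl ketone carbanion by the ester, and acidification with HCl gives compound 7.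

**Further compounds**
F1 | step 7 | 2-(3,5-dibromo-2-methoxyphenoxy)-3-methoxybenzaldehyde | COc1cccc(C=O)c1Oc1cc(Br)cc(Br)c1OC
F2 | step 7 | 2-(3,5-dibromo-2-methoxyphenoxy)-3-methoxyphenyl formate | COc1cccc(OC=O)c1Oc1cc(Br)cc(Br)c1OC
F3 | step 7 | 2-(3,5-dibromo-2-methoxyphenoxy)-3-methoxyphenol | COc1cccc(O)c1Oc1cc(Br)cc(Br)c1OC
F4 | step 6 | tert-butyl{[2-(3,5-dibromo-2-methoxyphenoxy)-3-methoxycyclopenta-1,3-dien-1-yl]oxy}dimethylsilane | CC(C)(C)[Si](C)(C)OC1=C(Oc2cc(Br)cc(Br)c2OC)C(OC)=CC1
F5 | step 6 | tert-butyl{[6,6-dibromo-2-(3,5-dibromo-2-methoxyphenoxy)-1-methoxybicyclo[3.1.0]hex-2-en-3-yl]oxy}dimethylsilane (racemic, cis-fused) | COC12C(Oc3cc(Br)cc(Br)c3OC)=C(O[Si](C)(C)C(C)(C)C)CC1C2(Br)Br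
F6 | step 6 | tert-butyl[4-bromo-2-(3,5-dibromo-2-methoxyphenoxy)-3-methoxyphenoxy]dimethylsilane | COc1c(Br)ccc(O[Si](C)(C)C(C)(C)C)c1Oc1cc(Br)cc(Br)c1OC
F7 | step 6 | 4-bromo-2-(3,5-dibromo-2-methoxyphenoxy)-3-methoxyphenol | COc1c(Br)ccc(O)c1Oc1cc(Br)cc(Br)c1OC
F8 | step 4 | methyl 5-(3,5-dibromo-2-methoxyphenoxy)-4-oxopentanoate | COC(=O)CCC(=O)COc1cc(Br)cc(Br)c1OC
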